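**Retrosynthetic overview**

1. The target is 5-methoxy-2-methyl-3-pentacosyl-1,4-benzoquinone (ring: C1=O, C2–CH3, C3–chain, C4=O, C5–OCH3, C6–H; chain C1′–C25′ counted from C3). It is cut at C11′–C12′ into tetradecylmagnesium chloride (C12′–C25′) and the ring-bearing C11 primary bromide. Forward, this is a copper-catalysed sp3–sp3 Kumada coupling that ends in the same flask with ferric chloride oxidation to the quinone.
2. Enabling feature: C11′ and C12′ are two unbranched CH2 groups without stereochemistry, ten methylenes away from ring carbon C3. The six-membered C1–C6 quinone ring can be held at the hydroquinone level, where the C1/C4 hydroxyls become a bis(chloromagnesium) aryloxide that Grignard and organocopper species leave alone. No protecting group is needed.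
3. The C3–C1′ bond is cut next: Jacobsen–Torssell decarboxylative radical alkylation of the C3–H of 2-methoxy-5-methyl-1,4-benzoquinone with 12-bromododecanoic acid, the carboxyl group serving as a traceless activating group.
4. Ring order: the only ring is never built. It is the benzene ring of commercial 2-methoxy-5-methylphenol and only changes oxidation level (phenol → quinone → hydroquinone → quinone).

Key step: step 4

Remark: the target has no stereocentre and no stereogenic double bond, so no configuration has to be set; tetradecylmagnesium chloride is taken as the commercial 1.0 M solution in THF.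

**Route**

Step 1
Reactants: 1 2-methoxy-5-methylphenol
Product: 2 2-methoxy-5-methyl-1,4-benzoquinone (in target numbering 5-methoxy-2-methyl, free C–H at C3 and C6)
Conditions: (KSO3)2NO (2.5 equiv), KH2PO4, H2O/acetone, 0 °C to rt
Reagents that add atoms: potassium nitrosodisulfonate (Fremy's salt), [K+].[K+].[O]N(S(=O)(=O)[O-])S(=O)(=O)[O-]
Why: Teuber oxidation: Fremy's radical abstracts the phenolic hydrogen, a second equivalent adds at the free para carbon and loss of imidodisulfonate should give the p-quinone, the normal outcome for a guaiacol-type phenol with an unsubstituted para position.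

Step 2
Reactants: 2 2-methoxy-5-methyl-1,4-benzoquinone (1.3 equiv); 3 12-bromododecanoic acid
Product: 4 3-(11-bromoundecyl)-5-methoxy-2-methyl-1,4-benzoquinone
Conditions: AgNO3 (0.2 equiv), (NH4)2S2O8 (1.3 equiv, added slowly), MeCN/H2O 1:1, 70 °C
Reagents that add atoms: none
Why: Jacobsen–Torssell reaction: Ag(I)/persulfate decarboxylates 3 to the primary 11-bromoundecyl radical, which adds to a quinone C–H and is re-oxidised to the alkylquinone, a reaction type closely precedented for ω-bromoalkanoic acids with methoxy-methyl-benzoquinones; the nucleophilic radical should choose C3–H on the methyl-bearing double bond because C6–H is the electron-rich β-carbon of the C5-methoxy enol ether, and the slight excess of 2 works against double alkylation.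

Step 3
Reactants: 4 3-(11-bromoundecyl)-5-methoxy-2-methyl-1,4-benzoquinone
Product: 5 3-(11-bromoundecyl)-5-methoxy-2-methylbenzene-1,4-diol
Conditions: Na2S2O4 (3 equiv), Et2O/H2O, rt, Ar
Reagents that add atoms: none
Why: Dithionite is the standard two-electron reductant for quinones in a two-phase system and leaves the primary alkyl bromide and the methoxy group untouched; the hydroquinone is kept under argon, dried azeotropically and used at once.

Step 4
Reactants: 5 3-(11-bromoundecyl)-5-methoxy-2-methylbenzene-1,4-diol; 6 tetradecylmagnesium chloride
Product: 10 5-methoxy-2-methyl-3-pentacosylcyclohexa-2,5-diene-1,4-dione (target), via bromoalkyl bis(chloromagnesium) aryloxide 7 (not isolated), via pentacosyl bis(chloromagnesium) aryloxide 8 (not isolated), via pentacosylhydroquinone 9 (not isolated)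
Conditions: 6 (3.4 equiv; 2 equiv first at 0 °C), then Li2CuCl4 (3 mol %), NMP (4 equiv), THF, 0 to 20 °C, Ar; then 1 M HCl, FeCl3 (2.5 equiv), Et2O/H2O, rt
Reagents that add atoms: none
Why: The first two equivalents of 6 only deprotonate the two phenolic OH of 5 to the bis(chloromagnesium) aryloxide 7, in which the ring has neither an electrophilic carbonyl nor an acidic proton left; Li2CuCl4 is then reduced by 6 to a tetradecylcuprate that displaces the unhindered primary bromide at C11′ by SN2-type oxidative addition and reductive elimination, forming the C11′–C12′ CH2–CH2 bond and giving 8. The closest known reaction type is the copper-catalysed alkyl–alkyl Kumada coupling with Li2CuCl4 in THF/NMP, which is also run on ω-bromo alcohols and ω-bromo acids as their magnesium salts. No ring is closed and no stereocentre is formed. The selectivity needed is cross-coupling at the C–Br bond over reduction, elimination and homocoupling and over any attack on the ring; the primary bromide, NMP as co-solvent (which should also keep 7 in solution) and the dianion form of the ring secure it. Acidification frees hydroquinone 9, and ferric chloride removes two electrons and two protons to return C1 and C4 to the quinone 10, so the chain union and the final oxidation level are reached in one operation.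

**Compound list**

1 | 2-methoxy-5-methylphenol | COc1ccc(C)cc1O | starting material
2 | 2-methoxy-5-methylcyclohexa-2,5-diene-1,4-dione (2-methoxy-5-methyl-1,4-benzoquinone) | COC1=CC(=O)C(C)=CC1=O | intermediate
3 | 12-bromododecanoic acid | OC(=O)CCCCCCCCCCCBr | starting material
4 | 3-(11-bromoundecyl)-5-methoxy-2-methylcyclohexa-2,5-diene-1,4-dione | BrCCCCCCCCCCCC1=C(C)C(=O)C=C(OC)C1=O | intermediate
5 | 3-(11-bromoundecyl)-5-methoxy-2-methylbenzene-1,4-diol | BrCCCCCCCCCCCc1c(C)c(O)cc(OC)c1O | intermediate
6 | tetradecylmagnesium chloride | CCCCCCCCCCCCCC[Mg]Cl | starting material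
7 | bis(chloromagnesium) 3-(11-bromoundecyl)-5-methoxy-2-methylbenzene-1,4-diolate | BrCCCCCCCCCCCc1c(C)c(O[Mg]Cl)cc(OC)c1O[Mg]Cl | intermediate
8 | bis(chloromagnesium) 5-methoxy-2-methyl-3-pentacosylbenzene-1,4-diolate | CCCCCCCCCCCCCCCCCCCCCCCCCc1c(C)c(O[Mg]Cl)cc(OC)c1O[Mg]Cl | intermediate
9 | 5-methoxy-2-methyl-3-pentacosylbenzene-1,4-diol | CCCCCCCCCCCCCCCCCCCCCCCCCc1c(C)c(O)cc(OC)c1O | intermediate
10 | 5-methoxy-2-methyl-3-pentacosylcyclohexa-2,5-diene-1,4-dione | CCCCCCCCCCCCCCCCCCCCCCCCCC1=C(C)C(=O)C=C(OC)C1=O | target

**Step count and risks**

Total step count: 4. Longest linear sequence: 4 steps (1 → 2 → 4 → 5 → 10); 3 and 6 are purchased.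

Steps most likely to fail:

1. Step 2 – loss of regiocontrol in the radical addition (attack at C6–H instead of C3–H) and double alkylation. The fallback sets out from 1 and comes back at 4; it fixes the chain position by a sigmatropic shift instead of a radical addition. 1 is O-allylated (allyl bromide, K2CO3, acetone) to 1-methoxy-4-methyl-2-(prop-2-en-1-yloxy)benzene F1. Aromatic Claisen rearrangement (N,N-diethylaniline, 200 °C) can deliver the allyl group only to the one free ortho carbon and should give 2-allyl-6-methoxy-3-methylphenol F2. Cross-metathesis with 10-bromodec-1-ene (Grubbs second-generation catalyst, CH2Cl2, 40 °C) should give 2-[(E)-11-bromoundec-2-en-1-yl]-6-methoxy-3-methylphenol F3 (E drawn; the Z isomer converges). Hydrogenation of the alkene (H2, RhCl(PPh3)3, benzene/EtOH) should give 2-(11-bromoundecyl)-6-methoxy-3-methylphenol F4. Teuber oxidation with Fremy's salt as in step 1 (the para position is free) then gives 4.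

2. Step 4 – aggregation or precipitation of the magnesium bis-aryloxide, so that the coupling stalls and reduction or elimination of the bromide takes over. The fallback sets out from 5 and comes back at 10; the ring is carried as its trimethyl ether. 5 is O-methylated (Me2SO4, K2CO3, acetone, reflux, Ar) to 3-(11-bromoundecyl)-1,2,5-trimethoxy-4-methylbenzene F5. The same copper-catalysed coupling with 6 (1.3 equiv) on this aprotic bromide should give 1,2,5-trimethoxy-4-methyl-3-pentacosylbenzene F6. Oxidative demethylation of the para-dimethoxy pair with ceric ammonium nitrate (MeCN/H2O, 0 °C) then gives 10.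

3. Step 3 – re-oxidation of the electron-rich hydroquinone by air during extraction and drying, so that quinone is carried into the Grignard step. The fallback sets out from 4 and comes back at 7; the reduced ring is trapped in the reduction flask. Reductive acetylation of 4 (Zn dust, Ac2O, Et3N, CH2Cl2, rt) should give the air-stable 3-(11-bromoundecyl)-5-methoxy-2-methyl-1,4-phenylene diacetate F7, which can be purified and stored. In the flask of step 4, methylmagnesium chloride (4.0 equiv, THF, 0 °C) removes both acetyl groups as tert-butoxide and leaves 7, which continues as in step 4.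

**Further compounds**

F1 | step 2 | 1-methoxy-4-methyl-2-(prop-2-en-1-yloxy)benzene | COc1ccc(C)cc1OCC=C
F2 | step 2 | 6-methoxy-3-methyl-2-(prop-2-en-1-yl)phenol | COc1ccc(C)c(CC=C)c1O
F3 | step 2 | 2-[(E)-11-bromoundec-2-en-1-yl]-6-methoxy-3-methylphenol | COc1ccc(C)c(C/C=C/CCCCCCCCBr)c1O
F4 | step 2 | 2-(11-bromoundecyl)-6-methoxy-3-methylphenol | COc1ccc(C)c(CCCCCCCCCCCBr)c1O
F5 | step 4 | 3-(11-bromoundecyl)-1,2,5-trimethoxy-4-methylbenzene | BrCCCCCCCCCCCc1c(C)c(OC)cc(OC)c1OC
F6 | step 4 | 1,2,5-trimethoxy-4-methyl-3-pentacosylbenzene | CCCCCCCCCCCCCCCCCCCCCCCCCc1c(C)c(OC)cc(OC)c1OC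
F7 | step 3 | 3-(11-bromoundecyl)-5-methoxy-2-methyl-1,4-phenylene diacetate | BrCCCCCCCCCCCc1c(C)c(OC(C)=O)cc(OC)c1OC(C)=O
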